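**Retrosynthetic overview**

1. Target 32 comes from its hydroquinone bis-methyl ether 31 by oxidation. Ether 31 is cut at C10–C11 into the primary Grignard reagent 30 (naphthalene plus C1–C10) and the secondary tosylate 18 (C11–C32), joined by a copper-catalysed SN2 coupling with inversion that also sets C11.
2. Enabling feature: C11 is an acyclic CH(CH3) between two unbranched CH2 groups (C10 and C12). It can therefore be bought as the carbinol carbon of (R)-propylene oxide and substituted cleanly. C7 and C15 lie four carbons to either side, and both map onto C3 of (S)-citronellyl bromide (C5–C10 and C13–C20).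
3. Right half 18: citronellyl Grignard plus (R)-propylene oxide (C12–C13), SeO2 oxidation of the E-methyl group (C20), then sulfone alkylation and Pd desulfonylation at C20–C21 with the 10,11-dihydrofarnesyl sulfone 6. Sulfone 6 comes from geranyl acetate, with C28–C29 made by Cu-catalysed Grignard coupling.
4. Left half 29: citronellyl bromide plus silylpropyne (C4–C5), ozonolysis (C10), Zr-catalysed methylalumination of the alkyne (C3–CH3, 2E), and Ni-catalysed coupling with the chloromethylnaphthalene 20 (C1–C2).
5. No ring is formed in the route: the naphthalene is bought as 19, and the quinone ring is only unmasked by oxidation in the last step.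

Key step: step 16

Remark: locants C1–C32 count the side chain from the ring, and the target is (7S,11R,15R), all-E; compounds 1, 4, 7, 8, 19 and 21 are taken as purchased.

**Tail sulfone (C21–C32)**

Step 1
Reactants: 1 geranyl acetate
Product: 2 (2E,6E)-8-hydroxy-3,7-dimethylocta-2,6-dien-1-yl acetate
Conditions: SeO2 (cat.), t-BuOOH, salicylic acid (cat.), CH2Cl2, rt
Reagents that add atoms: tert-butyl hydroperoxide CC(C)(C)OO (terminal oxidant; the oxygen is passed on through catalytic selenium dioxide O=[Se]=O)
Why: SeO2/t-BuOOH allylic oxidation (ene reaction, then [2,3]-shift) should go to the E-methyl group of the electron-rich terminal alkene, since the 2,3-alkene is deactivated by the allylic acetate, and give the E-allylic alcohol.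

Step 2
Reactants: 2 (2E,6E)-8-hydroxy-3,7-dimethylocta-2,6-dien-1-yl acetate
Product: 3 (2E,6E)-8-bromo-3,7-dimethylocta-2,6-dien-1-yl acetate
Conditions: CBr4, PPh3, CH2Cl2, 0 °C
Reagents that add atoms: carbon tetrabromide BrC(Br)(Br)Br
Why: Appel bromination of a primary allylic alcohol (SN2 on the alkoxyphosphonium ion) is neutral, so the acetate and both E-alkenes should be kept.

Step 3
Reactants: 3 (2E,6E)-8-bromo-3,7-dimethylocta-2,6-dien-1-yl acetate; 4 isopentylmagnesium bromide
Product: 5 (2E,6E)-3,7,11-trimethyldodeca-2,6-dien-1-yl acetate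
Conditions: Li2CuCl4 (cat.), THF, −78 → −40 °C
Reagents that add atoms: none
Why: Copper-catalysed Grignard cross-coupling (Kochi/Fouquet–Schlosser type) should displace the primary allylic bromide at its α-carbon much faster than it touches the allylic acetate at low temperature, as is known for 4-halo-2-alkenyl acetates.

Step 4
Reactants: 5 (2E,6E)-3,7,11-trimethyldodeca-2,6-dien-1-yl acetate
Product: 6 [(2E,6E)-3,7,11-trimethyldodeca-2,6-dien-1-yl]sulfonylbenzene
Conditions: PhSO2Na, Pd(PPh3)4 (cat.), THF/MeOH, rt → 50 °C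
Reagents that add atoms: sodium benzenesulfinate [Na+].[O-]S(=O)c1ccccc1
Why: Tsuji–Trost-type allylic substitution by sulfinate should end at the thermodynamically preferred primary allyl sulfone, and the 3,3-disubstituted π-allyl terminus does not undergo syn/anti exchange, so the 2E geometry is expected to persist.

**Right half (C11–C32)**

Step 5
Reactants: 7 (S)-citronellyl bromide; 8 (R)-propylene oxide
Product: 11 (2R,6R)-6,10-dimethylundec-9-en-2-yl pivalate, via citronellyl Grignard reagent 9 (not isolated), via bromomagnesium alkoxide 10 (not isolated)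
Conditions: Mg, THF, 40 °C; then CuI (cat.), 8, −30 → 0 °C; then PivCl, DMAP (cat.), 0 °C → rt
Reagents that add atoms: pivaloyl chloride CC(C)(C)C(Cl)=O
Why: CuI-catalysed epoxide opening by the primary Grignard reagent at the CH2 terminus breaks no bond at either stereocentre (future C11 and C15), and the magnesium alkoxide is acylated in the same flask.

Step 6
Reactants: 11 (2R,6R)-6,10-dimethylundec-9-en-2-yl pivalate
Product: 12 (2R,6R,9E)-11-hydroxy-6,10-dimethylundec-9-en-2-yl pivalate
Conditions: SeO2 (cat.), t-BuOOH, salicylic acid (cat.), CH2Cl2, rt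
Reagents that add atoms: tert-butyl hydroperoxide CC(C)(C)OO (terminal oxidant; the oxygen is passed on through catalytic selenium dioxide O=[Se]=O)
Why: SeO2/t-BuOOH allylic oxidation of the only alkene should take place at its E-methyl group and give the E-allylic alcohol (future C20), with the pivalate inert.

Step 7
Reactants: 12 (2R,6R,9E)-11-hydroxy-6,10-dimethylundec-9-en-2-yl pivalate
Product: 13 (2R,6R,9E)-11-bromo-6,10-dimethylundec-9-en-2-yl pivalate
Conditions: CBr4, PPh3, CH2Cl2, 0 °C
Reagents that add atoms: carbon tetrabromide BrC(Br)(Br)Br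
Why: Appel bromination of the primary allylic alcohol proceeds by SN2 without allylic shift, so the 9E geometry and the ester should be kept.

Step 8
Reactants: 6 [(2E,6E)-3,7,11-trimethyldodeca-2,6-dien-1-yl]sulfonylbenzene; 13 (2R,6R,9E)-11-bromo-6,10-dimethylundec-9-en-2-yl pivalate
Product: 15 (2R,6R,9E,13E,17E)-6,10,14,18,22-pentamethyl-12-(phenylsulfonyl)tricosa-9,13,17-trien-2-yl pivalate (both C12 epimers), via lithiated sulfone 14 (not isolated)
Conditions: 6, n-BuLi, THF/DMPU, −78 °C; then 13, −78 → −40 °C
Reagents that add atoms: none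
Why: Biellmann-type alkylation of the α-sulfonyl allyl anion with a primary allylic bromide forms C20–C21 by SN2 at the α-carbon with all alkene geometries kept; the unselective sulfone-bearing centre is removed in step 9, and the hindered pivalate should survive at −78 °C.

Step 9
Reactants: 15 (2R,6R,9E,13E,17E)-6,10,14,18,22-pentamethyl-12-(phenylsulfonyl)tricosa-9,13,17-trien-2-yl pivalate
Product: 17 (2R,6R,9E,13E,17E)-6,10,14,18,22-pentamethyltricosa-9,13,17-trien-2-ol, via desulfonylated pivalate 16 (not isolated)
Conditions: PdCl2(dppp) (cat.), LiEt3BH (excess), THF, 0 °C → rt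
Reagents that add atoms: none
Why: Pd(0)-catalysed hydride substitution of the allylic sulfone should deliver hydride to the less substituted π-allyl terminus without alkene shift or loss of E geometry, and the excess LiEt3BH then cleaves the pivalate reductively on warming.

Step 10
Reactants: 17 (2R,6R,9E,13E,17E)-6,10,14,18,22-pentamethyltricosa-9,13,17-trien-2-ol
Product: 18 (2R,6R,9E,13E,17E)-6,10,14,18,22-pentamethyltricosa-9,13,17-trien-2-yl 4-methylbenzenesulfonate
Conditions: TsCl, Et3N, DMAP (cat.), CH2Cl2, 0 °C → rt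
Reagents that add atoms: 4-toluenesulfonyl chloride Cc1ccc(cc1)S(Cl)(=O)=O
Why: O-Sulfonylation of the secondary alcohol breaks no bond at the carbinol carbon, so the (R) configuration is retained.

**Left half (naphthalene plus C1–C10)**

Step 11
Reactants: 19 1,4-dimethoxy-2-methylnaphthalene
Product: 20 2-(chloromethyl)-1,4-dimethoxy-3-methylnaphthalene
Conditions: (CH2O)n, HCl (conc.), AcOH, rt
Reagents that add atoms: formaldehyde (as paraformaldehyde) C=O; hydrogen chloride Cl
Why: Blanc chloromethylation should occur at C3, the only free position of the electron-rich substituted ring.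

Step 12
Reactants: 21 1-(trimethylsilyl)propyne; 7 (S)-citronellyl bromide
Product: 23 [(6R)-6,10-dimethylundec-9-en-1-yn-1-yl]trimethylsilane, via lithiated silylpropyne 22 (not isolated)
Conditions: 21, n-BuLi, THF, −78 °C; then 7, HMPA, −78 °C → rt
Reagents that add atoms: none
Why: Alkylation of 3-lithio-1-(trimethylsilyl)propyne at its propargylic carbon by the primary bromide (SN2) adds C2–C4 and leaves the remote stereocentre untouched.

Step 13
Reactants: 23 [(6R)-6,10-dimethylundec-9-en-1-yn-1-yl]trimethylsilane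
Product: 26 (4R)-4-methylnon-8-yn-1-ol, via silyl alkynal 24 (not isolated), via silyl alkynol 25 (not isolated)
Conditions: O3, CH2Cl2/MeOH, −78 °C (indicator end point); NaBH4, −78 °C → rt; then K2CO3, MeOH, rt
Reagents that add atoms: ozone [O-][O+]=O
Why: Ozonolysis with reductive work-up should cleave the trisubstituted alkene far faster than the silylalkyne and give the C10 alcohol, and K2CO3/MeOH then removes the alkynyl silyl group by protodesilylation.

Step 14
Reactants: 26 (4R)-4-methylnon-8-yn-1-ol
Product: 27 (6R)-9-chloro-6-methylnon-1-yne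
Conditions: PPh3, NCS, THF, 0 °C → rt
Reagents that add atoms: N-chlorosuccinimide O=C1CCC(=O)N1Cl
Why: Appel-type chlorination is an SN2 reaction at the primary carbon under neutral conditions, which the terminal alkyne tolerates.

Step 15
Reactants: 27 (6R)-9-chloro-6-methylnon-1-yne; 20 2-(chloromethyl)-1,4-dimethoxy-3-methylnaphthalene
Product: 29 2-[(2E,7R)-10-chloro-3,7-dimethyldec-2-en-1-yl]-1,4-dimethoxy-3-methylnaphthalene, via alkenylalane 28 (not isolated)
Conditions: Me3Al, Cp2ZrCl2 (cat.), CH2Cl2, 0 °C → rt; then 20, Ni(PPh3)4 (cat., from NiCl2(PPh3)2/n-BuLi), THF, rt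
Reagents that add atoms: trimethylaluminium C[Al](C)C
Why: Negishi zirconium-catalysed carboalumination adds methyl and aluminium syn across the terminal alkyne (methyl to the internal carbon), and the nickel-catalysed cross-coupling of the alkenylalane with the benzylic chloride proceeds with retention, which should set the 2E trisubstituted alkene; the primary alkyl chloride is inert to both metals.

**Fragment union and end game**

Step 16
Reactants: 29 2-[(2E,7R)-10-chloro-3,7-dimethyldec-2-en-1-yl]-1,4-dimethoxy-3-methylnaphthalene; 18 (2R,6R,9E,13E,17E)-6,10,14,18,22-pentamethyltricosa-9,13,17-trien-2-yl 4-methylbenzenesulfonate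
Product: 31 2-[(2E,7S,11R,15R,18E,22E,26E)-3,7,11,15,19,23,27,31-octamethyldotriaconta-2,18,22,26-tetraen-1-yl]-1,4-dimethoxy-3-methylnaphthalene, via left-half Grignard reagent 30 (not isolated)
Conditions: Mg (activated, BrCH2CH2Br cat.), THF, 60 °C; then 18, CuI (cat.), TMEDA, LiOMe, THF, 0 °C
Reagents that add atoms: none
Why: The chloride is turned into the primary Grignard reagent 30, which transmetalates to an alkylcuprate that attacks C11 of tosylate 18 from the face opposite the leaving group (SN2-type oxidative addition, then reductive elimination), so the C10–C11 bond should form with Walden inversion. The closest known reaction type is the copper-catalysed cross-coupling of unactivated secondary alkyl tosylates with alkyl Grignard reagents, which is stereoinvertive. No ring is closed. The only new stereocentre, C11, is controlled by the carbinol configuration bought with (R)-propylene oxide: the (R)-tosylate gives by inversion the arrangement that is (11R) in the product (the descriptor stays R only because the CIP ranking of the substituents changes), while C7 and C15, both from (S)-citronellyl bromide, are spectators. The step needs substitution to win over E2 elimination and over attack at sulfur, and this is secured by the substrate, in which C11 carries only a methyl group and an unbranched CH2 chain (no β-branching, no ring), by the unhindered primary nucleophile, and by TMEDA/LiOMe at 0 °C. The quinone is masked as the bis-methyl ether, so only aryl ethers and trisubstituted alkenes face the organometallic.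

Step 17
Reactants: 31 2-[(2E,7S,11R,15R,18E,22E,26E)-3,7,11,15,19,23,27,31-octamethyldotriaconta-2,18,22,26-tetraen-1-yl]-1,4-dimethoxy-3-methylnaphthalene
Product: 32 2-methyl-3-[(2E,7S,11R,15R,18E,22E,26E)-3,7,11,15,19,23,27,31-octamethyldotriaconta-2,18,22,26-tetraen-1-yl]naphthalene-1,4-dione
Conditions: (NH4)2Ce(NO3)6, MeCN/H2O (CH2Cl2 co-solvent), 0 °C
Reagents that add atoms: water O
Why: Ceric ammonium nitrate oxidative demethylation of the 1,4-dimethoxynaphthalene should give the 1,4-naphthoquinone, while the isolated trisubstituted alkenes and the three stereocentres are not affected.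

**Compound list**

1 | geranyl acetate, (2E)-3,7-dimethylocta-2,6-dien-1-yl acetate | CC(C)=CCC/C(C)=C/COC(C)=O | starting material
2 | (2E,6E)-8-hydroxy-3,7-dimethylocta-2,6-dien-1-yl acetate | OC/C(C)=C/CC/C(C)=C/COC(C)=O | intermediate
3 | (2E,6E)-8-bromo-3,7-dimethylocta-2,6-dien-1-yl acetate | BrC/C(C)=C/CC/C(C)=C/COC(C)=O | intermediate
4 | isopentylmagnesium bromide | CC(C)CC[Mg]Br | starting material
5 | (2E,6E)-3,7,11-trimethyldodeca-2,6-dien-1-yl acetate | CC(C)CCC/C(C)=C/CC/C(C)=C/COC(C)=O | intermediate
6 | [(2E,6E)-3,7,11-trimethyldodeca-2,6-dien-1-yl]sulfonylbenzene | CC(C)CCC/C(C)=C/CC/C(C)=C/CS(=O)(=O)c1ccccc1 | intermediate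
7 | (S)-citronellyl bromide, (6S)-8-bromo-2,6-dimethyloct-2-ene | C[C@@H](CCC=C(C)C)CCBr | starting material
8 | (R)-propylene oxide, (2R)-2-methyloxirane | C[C@@H]1CO1 | starting material
9 | [(3S)-3,7-dimethyloct-6-en-1-yl]magnesium bromide | C[C@@H](CCC=C(C)C)CC[Mg]Br | intermediate
10 | bromomagnesium (2R,6R)-6,10-dimethylundec-9-en-2-olate | C[C@@H](O[Mg]Br)CCC[C@@H](C)CCC=C(C)C | intermediate
11 | (2R,6R)-6,10-dimethylundec-9-en-2-yl pivalate | C[C@@H](OC(=O)C(C)(C)C)CCC[C@@H](C)CCC=C(C)C | intermediate
12 | (2R,6R,9E)-11-hydroxy-6,10-dimethylundec-9-en-2-yl pivalate | C[C@@H](OC(=O)C(C)(C)C)CCC[C@@H](C)CC/C=C(\C)CO | intermediate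
13 | (2R,6R,9E)-11-bromo-6,10-dimethylundec-9-en-2-yl pivalate | C[C@@H](OC(=O)C(C)(C)C)CCC[C@@H](C)CC/C=C(\C)CBr | intermediate
14 | [(2E,6E)-3,7,11-trimethyl-1-(phenylsulfonyl)dodeca-2,6-dien-1-yl]lithium | [Li]C(/C=C(\C)CC/C=C(\C)CCCC(C)C)S(=O)(=O)c1ccccc1 | intermediate
15 | (2R,6R,9E,13E,17E)-6,10,14,18,22-pentamethyl-12-(phenylsulfonyl)tricosa-9,13,17-trien-2-yl pivalate (C12 epimers) | C[C@@H](OC(=O)C(C)(C)C)CCC[C@@H](C)CC/C=C(\C)CC(/C=C(\C)CC/C=C(\C)CCCC(C)C)S(=O)(=O)c1ccccc1 | intermediate
16 | (2R,6R,9E,13E,17E)-6,10,14,18,22-pentamethyltricosa-9,13,17-trien-2-yl pivalate | C[C@@H](OC(=O)C(C)(C)C)CCC[C@@H](C)CC/C=C(\C)CC/C=C(\C)CC/C=C(\C)CCCC(C)C | intermediate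
17 | (2R,6R,9E,13E,17E)-6,10,14,18,22-pentamethyltricosa-9,13,17-trien-2-ol | C[C@@H](O)CCC[C@@H](C)CC/C=C(\C)CC/C=C(\C)CC/C=C(\C)CCCC(C)C | intermediate
18 | (2R,6R,9E,13E,17E)-6,10,14,18,22-pentamethyltricosa-9,13,17-trien-2-yl 4-methylbenzenesulfonate | C[C@@H](OS(=O)(=O)c1ccc(C)cc1)CCC[C@@H](C)CC/C=C(\C)CC/C=C(\C)CC/C=C(\C)CCCC(C)C | intermediate
19 | 1,4-dimethoxy-2-methylnaphthalene | COc1cc(C)c(OC)c2ccccc12 | starting material
20 | 2-(chloromethyl)-1,4-dimethoxy-3-methylnaphthalene | COc1c(C)c(CCl)c(OC)c2ccccc12 | intermediate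
21 | 1-(trimethylsilyl)propyne, trimethyl(prop-1-yn-1-yl)silane | CC#C[Si](C)(C)C | starting material
22 | [3-(trimethylsilyl)prop-2-yn-1-yl]lithium | [Li]CC#C[Si](C)(C)C | intermediate
23 | [(6R)-6,10-dimethylundec-9-en-1-yn-1-yl]trimethylsilane | C[C@@H](CCC=C(C)C)CCCC#C[Si](C)(C)C | intermediate
24 | (4R)-4-methyl-9-(trimethylsilyl)non-8-ynal | C[C@@H](CCC=O)CCCC#C[Si](C)(C)C | intermediate
25 | (4R)-4-methyl-9-(trimethylsilyl)non-8-yn-1-ol | C[C@@H](CCCO)CCCC#C[Si](C)(C)C | intermediate
26 | (4R)-4-methylnon-8-yn-1-ol | C[C@@H](CCCO)CCCC#C | intermediate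
27 | (6R)-9-chloro-6-methylnon-1-yne | C[C@@H](CCCCl)CCCC#C | intermediate
28 | [(1E,6R)-9-chloro-2,6-dimethylnon-1-en-1-yl]dimethylalumane | C[Al](C)/C=C(\C)CCC[C@@H](C)CCCCl | intermediate
29 | 2-[(2E,7R)-10-chloro-3,7-dimethyldec-2-en-1-yl]-1,4-dimethoxy-3-methylnaphthalene | COc1c(C)c(C/C=C(\C)CCC[C@@H](C)CCCCl)c(OC)c2ccccc12 | intermediate
30 | [(4R,8E)-10-(1,4-dimethoxy-3-methylnaphthalen-2-yl)-4,8-dimethyldec-8-en-1-yl]magnesium chloride | COc1c(C)c(C/C=C(\C)CCC[C@@H](C)CCC[Mg]Cl)c(OC)c2ccccc12 | intermediate
31 | 2-[(2E,7S,11R,15R,18E,22E,26E)-3,7,11,15,19,23,27,31-octamethyldotriaconta-2,18,22,26-tetraen-1-yl]-1,4-dimethoxy-3-methylnaphthalene | COc1c(C)c(C/C=C(\C)CCC[C@@H](C)CCC[C@@H](C)CCC[C@@H](C)CC/C=C(\C)CC/C=C(\C)CC/C=C(\C)CCCC(C)C)c(OC)c2ccccc12 | intermediate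
32 | 2-methyl-3-[(2E,7S,11R,15R,18E,22E,26E)-3,7,11,15,19,23,27,31-octamethyldotriaconta-2,18,22,26-tetraen-1-yl]naphthalene-1,4-dione | CC1=C(C/C=C(\C)CCC[C@@H](C)CCC[C@@H](C)CCC[C@@H](C)CC/C=C(\C)CC/C=C(\C)CC/C=C(\C)CCCC(C)C)C(=O)c2ccccc2C1=O | target

**Step count**

Total: 17 steps. Longest linear sequence: 9 steps (1, 2, 3, 4, 8, 9, 10, 16, 17).

**Steps most likely to fail, with fallbacks**

Step 16. The secondary tosylate may undergo E2 elimination faster than substitution, or the substitution may be so slow that the Grignard reagent is lost by protonation and homocoupling. The fallback keeps the same bond and the same inversion at C11 but uses a stabilised carbanion as nucleophile. It sets out from 29 and 18. Chloride 29 is heated with PhSO2Na and catalytic NaI in DMF to give the left-half phenyl sulfone F1. Its α-lithio derivative (n-BuLi, THF/HMPA, −78 → 0 °C) is alkylated by tosylate 18 in an SN2 reaction to give the C10-sulfonyl coupling product F2 as a mixture of C10 epimers. Reductive desulfonylation with Na(Hg)/Na2HPO4 in MeOH/THF then returns to the route at 31.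

Step 3. The Grignard reagent may fail to distinguish the two allylic leaving groups, may add to the ester carbonyl, or may attack the γ-carbon with allylic transposition. The fallback makes C28–C29 by sulfone carbanion chemistry and sets out from 3. Isopentyl phenyl sulfone F3, made from 1-bromo-3-methylbutane and PhSO2Na in DMF, is lithiated (n-BuLi, THF, −78 °C) and alkylated by bromide 3 at −78 °C to give the sulfonyl acetate F4. Na(Hg)/Na2HPO4 in MeOH, followed by K2CO3 in MeOH, removes the sulfonyl and acetyl groups and gives 10,11-dihydrofarnesol F5. PBr3 in Et2O at 0 °C converts this into the allylic bromide F6, and PhSO2Na in DMF returns to the route at 6, so that step 4 is bypassed as well.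

Step 15. The carbometalation may be incomplete or regio-unselective, and in the nickel cycle a methyl group may be transferred from aluminium instead of the alkenyl group. The fallback reverses the polarity of the coupling and sets out from 27 and 20. Alkenylalane 28 is formed as before and quenched with I2 to give the E-alkenyl iodide F7, which is purified. Chloride 20 is treated with zinc dust and LiCl in THF to give the benzylic zinc chloride F8. A Pd(PPh3)4-catalysed Negishi coupling of F7 with F8 in THF at rt, which proceeds with retention of alkene geometry, returns to the route at 29.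

**Further compounds**

F1 | step 16 | 1,4-dimethoxy-2-methyl-3-[(2E,7R)-3,7-dimethyl-10-(phenylsulfonyl)dec-2-en-1-yl]naphthalene | COc1c(C)c(C/C=C(\C)CCC[C@@H](C)CCCS(=O)(=O)c3ccccc3)c(OC)c2ccccc12
F2 | step 16 | 2-[(2E,7R,11S,15R,18E,22E,26E)-3,7,11,15,19,23,27,31-octamethyl-10-(phenylsulfonyl)dotriaconta-2,18,22,26-tetraen-1-yl]-1,4-dimethoxy-3-methylnaphthalene (C10 epimers) | COc1c(C)c(C/C=C(\C)CCC[C@@H](C)CCC(S(=O)(=O)c3ccccc3)[C@@H](C)CCC[C@@H](C)CC/C=C(\C)CC/C=C(\C)CC/C=C(\C)CCCC(C)C)c(OC)c2ccccc12
F3 | step 3 | (3-methylbutylsulfonyl)benzene | CC(C)CCS(=O)(=O)c1ccccc1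
F4 | step 3 | (2E,6E)-3,7,11-trimethyl-9-(phenylsulfonyl)dodeca-2,6-dien-1-yl acetate | CC(C)CC(S(=O)(=O)c1ccccc1)C/C(C)=C/CC/C(C)=C/COC(C)=O
F5 | step 3 | (2E,6E)-3,7,11-trimethyldodeca-2,6-dien-1-ol | CC(C)CCC/C(C)=C/CC/C(C)=C/CO
F6 | step 3 | (2E,6E)-1-bromo-3,7,11-trimethyldodeca-2,6-diene | CC(C)CCC/C(C)=C/CC/C(C)=C/CBr
F7 | step 15 | (1E,6R)-9-chloro-1-iodo-2,6-dimethylnon-1-ene | I/C=C(\C)CCC[C@@H](C)CCCCl
F8 | step 15 | [(1,4-dimethoxy-3-methylnaphthalen-2-yl)methyl]zinc chloride | COc1c(C)c(C[Zn]Cl)c(OC)c2ccccc12
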